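The ring stereocentres hang on an open C3–C8 chain, reached by cutting the 1,2-dioxane (O1–O2–C3–C4–C5–C6) at O2–C3 and O1–C6. The key step exploits the ethyl-branched C4 methine that sits between C3 and the C5 methylene leading to quaternary C6. In one pot allyl alcohol (C3–C5) is ethyl-aluminated enantioselectively and the alkylalane is coupled with a (Z)-alkenyl iodide (C6–C8). This forms C4–Et and C5–C6, sets 4R and installs a geometrically pure C6=C7 olefin. That olefin later carries the C6 peroxide (Sharpless epoxidation, perhydrolysis with inversion). C3 is alkylated through a peroxycarbenium ion and C8–C14 arrive by Negishi couplings. The precursor is TBS-protected (Z)-3-iodopent-2-en-1-ol.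

Key step: step 3

Numbering: C1 is the carboxyl carbon, C2 its methylene, the ring is O1–O2–C3–C4–C5–C6, and the side chain runs C7–C14.

Assumption: the aluminium alkoxide of allyl alcohol is taken to follow the facial preference that (NMI)2ZrCl2 shows with simple 1-alkenes, which points to the (+)-antipode for 2R in 9; should a trial run show the opposite sense, the (−)-antipode is used and nothing else changes.

Step 1
Reactants: 1 pent-2-yn-1-ol
Product: 3 (2Z)-3-iodopent-2-en-1-ol, via cyclic sodium alkenylalanate 2 (not isolated)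
Conditions: NaAlH2(OCH2CH2OCH3)2, THF, 0 °C to rt; then I2, THF, −78 to 0 °C
Reagents that add atoms: iodine, II
Why: Alkoxide-directed trans-hydroalumination of the propargylic alcohol puts aluminium on C3 and hydride on C2, and iodinolysis with retention should give the Z iodide with iodine cis to the hydroxymethyl group.

Step 2
Reactants: 3 (2Z)-3-iodopent-2-en-1-ol
Product: 4 tert-butyl-[(2Z)-3-iodopent-2-enoxy]dimethylsilane
Conditions: TBSCl, imidazole, CH2Cl2, 0 °C to rt
Reagents that add atoms: tert-butyldimethylsilyl chloride, CC(C)(C)[Si](C)(C)Cl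
Why: Standard silylation of a primary alcohol gives an ether that is inert to alanes and is later removed by acidic methanol in the acetalisation step.

Step 3
Reactants: 5 allyl alcohol; 6 triethylaluminium; 4 tert-butyl-[(2Z)-3-iodopent-2-enoxy]dimethylsilane
Product: 9 (2R,4Z)-6-[tert-butyl(dimethyl)silyl]oxy-2,4-diethylhex-4-en-1-ol, via diethylaluminium allyloxide 7 (not isolated), via (4S)-2,4-diethyl-1,2-oxaluminolane 8 (not isolated)
Conditions: Et3Al, CH2Cl2, 0 °C; bis(1-neomenthylindenyl)zirconium dichloride [(+)-(NMI)2ZrCl2] (5 mol %), isobutylaluminoxane, 0 °C to rt; volatiles off in vacuo; Zn(OTf)2, DMF, 70 °C; then 4, PdCl2(DPEphos) (3 mol %), iBu2AlH (6 mol %), rt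
Reagents that add atoms: none
Why: The aluminium alkoxide of allyl alcohol undergoes zirconium-catalysed asymmetric carboalumination, the chiral ethylzirconium species adding across the terminal alkene with ethyl on the internal carbon (C4) and metal on the terminal carbon (C5); zirconium-to-aluminium exchange gives alane 8, which Zn(OTf)2 activates for palladium-catalysed Negishi-type coupling with iodide 4. The closest known reaction type is the one-pot asymmetric carboalumination–palladium cross-coupling of 1-alkenes with alkenyl halides. No ring is closed. The C4 stereocentre (2R in 9) is set by the enantiofacial preference of the neomenthylindenyl ligands alone; isobutylaluminoxane is chosen as activator because methylaluminoxane would feed methyl groups into the alkyl transfer. The step needs ethyl delivery to the internal carbon (secured by the monosubstituted alkene), retention of the Z geometry (secured by stereoretentive oxidative addition and reductive elimination at palladium) and transfer of the branched alkyl ahead of residual ethyl (helped by stripping excess Et3Al and by the easy separation of the non-polar ethyl-coupled ether from alcohol 9). A shortfall in enantiomeric purity should be removed later, because the reagent-controlled epoxidation of step 6 turns the minor C4 antipode into a separable diastereomer.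

Step 4
Reactants: 9 (2R,4Z)-6-[tert-butyl(dimethyl)silyl]oxy-2,4-diethylhex-4-en-1-ol
Product: 10 (2R,4Z)-6-[tert-butyl(dimethyl)silyl]oxy-2,4-diethylhex-4-enal
Conditions: Dess–Martin periodinane, NaHCO3, CH2Cl2, 0 °C; used crude
Reagents that add atoms: none
Why: Buffered Dess–Martin oxidation is non-basic, so the α-branched aldehyde should form without epimerisation at C4.

Step 5
Reactants: 10 (2R,4Z)-6-[tert-butyl(dimethyl)silyl]oxy-2,4-diethylhex-4-enal
Product: 12 (2Z,5R)-3,5-diethyl-6,6-dimethoxyhex-2-en-1-ol, via silyl ether acetal 11 (not isolated)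
Conditions: HC(OMe)3, CSA (10 mol %), MeOH, 0 °C to rt
Reagents that add atoms: trimethyl orthoformate, COC(OC)OC; methanol, CO
Why: Acid-catalysed acetalisation driven by the orthoformate masks C3, and the same acidic methanol cleaves the primary allylic silyl ether, while the low temperature should keep the acetal from enolising.

Step 6
Reactants: 12 (2Z,5R)-3,5-diethyl-6,6-dimethoxyhex-2-en-1-ol
Product: 13 [(2R,3S)-3-ethyl-3-[(2R)-2-ethyl-3,3-dimethoxypropyl]oxiran-2-yl]methanol
Conditions: Ti(OiPr)4 (10 mol %), D-(−)-diethyl tartrate (12 mol %), t-BuOOH, 4 Å molecular sieves, CH2Cl2, −20 °C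
Reagents that add atoms: tert-butyl hydroperoxide, CC(C)(C)OO
Why: Sharpless asymmetric epoxidation of the 3,3-disubstituted allylic alcohol is reagent-controlled, and the D-tartrate should deliver oxygen to the face that gives the (6S,7R) epoxide needed for 6R after inversion.

Step 7
Reactants: 13 [(2R,3S)-3-ethyl-3-[(2R)-2-ethyl-3,3-dimethoxypropyl]oxiran-2-yl]methanol
Product: 15 (1R)-1-[(3R,5R,6RS)-3,5-diethyl-6-methoxy-1,2-dioxan-3-yl]ethane-1,2-diol, via hydroperoxy diol acetal 14 (not isolated)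
Conditions: H2O2 (anhydrous, Et2O, 5 equiv), H3PMo12O40 (cat.), 0 °C to rt; aqueous NaHCO3 wash; then PPTS, MeOH, rt
Reagents that add atoms: hydrogen peroxide, OO
Why: Acid-catalysed perhydrolysis should open the trisubstituted epoxide at tertiary C6 with inversion, and the tertiary hydroperoxide (or the hydroperoxy acetal formed by exchange at C3) closes the six-membered peroxyacetal by intramolecular transacetalisation, after which methanol and PPTS funnel exchange products to the methyl peroxyacetal.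

Step 8
Reactants: 15 (1R)-1-[(3R,5R,6RS)-3,5-diethyl-6-methoxy-1,2-dioxan-3-yl]ethane-1,2-diol
Product: 16 (3R,5R,6RS)-3,5-diethyl-6-methoxy-1,2-dioxane-3-carbaldehyde
Conditions: NaIO4, THF/pH 7 buffer, 0 °C
Reagents that add atoms: none
Why: Periodate glycol cleavage removes C8 under neutral conditions that leave the dialkyl peroxide and the peroxyacetal alone, and the aldehyde sits on a quaternary carbon and cannot epimerise.

Step 9
Reactants: 16 (3R,5R,6RS)-3,5-diethyl-6-methoxy-1,2-dioxane-3-carbaldehyde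
Product: 17 (3RS,4R,6R)-6-(2,2-dibromoethenyl)-4,6-diethyl-3-methoxy-1,2-dioxane
Conditions: CBr4, PPh3, Zn, CH2Cl2, rt (ylide preformed); then 16, 0 °C to rt
Reagents that add atoms: carbon tetrabromide, BrC(Br)(Br)Br
Why: Corey–Fuchs dibromo-olefination with the preformed ylide returns C8 as a dibromomethylene group and keeps free phosphine away from the peroxide.

Step 10
Reactants: 17 (3RS,4R,6R)-6-(2,2-dibromoethenyl)-4,6-diethyl-3-methoxy-1,2-dioxane
Product: 18 methyl 2-[(3R,4R,6R)-6-(2,2-dibromoethenyl)-4,6-diethyl-1,2-dioxan-3-yl]acetate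
Conditions: CH2=C(OMe)OTBS (3 equiv), TMSOTf (0.3 equiv), CH2Cl2, −78 °C
Reagents that add atoms: 1-(tert-butyldimethylsilyloxy)-1-methoxyethene, C=C(OC)O[Si](C)(C)C(C)(C)C
Why: TMSOTf ionises the methoxy group to a peroxycarbenium ion that the silyl ketene acetal traps (Mukaiyama-type substitution of a peroxyacetal); the cis-4,6 substituents lock the half-chair with the C4 ethyl pseudo-equatorial, so axial chair-like attack should place the acetate arm cis to that ethyl and give 3R, while the electron-poor dibromo-olefin keeps the allylic C6–O bond from ionising.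

Step 11
Reactants: 19 (3E)-hex-3-enoic acid; 20 (4S)-4-benzyl-1,3-oxazolidin-2-one
Product: 22 (4S)-4-benzyl-3-[(3E)-hex-3-enoyl]-1,3-oxazolidin-2-one, via pivalic mixed anhydride 21 (not isolated)
Conditions: PivCl, Et3N, THF, −78 to 0 °C; then 20/n-BuLi, THF, −78 °C
Reagents that add atoms: none
Why: N-acylation of the lithiated Evans auxiliary by the mixed anhydride proceeds at low temperature, which should keep the β,γ-olefin out of conjugation.

Step 12
Reactants: 22 (4S)-4-benzyl-3-[(3E)-hex-3-enoyl]-1,3-oxazolidin-2-one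
Product: 24 (4S)-4-benzyl-3-[(2S,3E)-2-ethylhex-3-enoyl]-1,3-oxazolidin-2-one, via sodium Z-enolate 23 (not isolated)
Conditions: NaN(SiMe3)2, THF, −78 °C; then EtI (5 equiv), −78 to −30 °C
Reagents that add atoms: iodoethane, CCI
Why: Evans alkylation of the chelated Z-enolate occurs at the α-carbon on the face away from the benzyl group, which sets the future C10 stereocentre, and the minor diastereomer is removed by chromatography.

Step 13
Reactants: 24 (4S)-4-benzyl-3-[(2S,3E)-2-ethylhex-3-enoyl]-1,3-oxazolidin-2-one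
Product: 25 (2S,3E)-2-ethylhex-3-en-1-ol
Conditions: LiBH4, MeOH (1 equiv), Et2O, 0 °C
Reagents that add atoms: none
Why: Reductive cleavage of the imide releases the primary alcohol and the recoverable auxiliary without touching the α-stereocentre or the olefin.

Step 14
Reactants: 25 (2S,3E)-2-ethylhex-3-en-1-ol
Product: 26 (3S,4E)-3-(iodomethyl)hept-4-ene
Conditions: I2, PPh3, imidazole, CH2Cl2, 0 °C
Reagents that add atoms: iodine, II
Why: Appel-type iodination replaces the primary hydroxyl by SN2 at a carbon that is not stereogenic.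

Step 15
Reactants: 26 (3S,4E)-3-(iodomethyl)hept-4-ene; 18 methyl 2-[(3R,4R,6R)-6-(2,2-dibromoethenyl)-4,6-diethyl-1,2-dioxan-3-yl]acetate
Product: 29 methyl 2-[(3R,4R,6R)-6-[(1Z,4R,5E)-2-bromo-4-ethylocta-1,5-dienyl]-4,6-diethyl-1,2-dioxan-3-yl]acetate, via alkyllithium 27 (not isolated), via alkylzinc bromide 28 (not isolated)
Conditions: 26, t-BuLi (2.1 equiv), Et2O, −78 °C; ZnBr2, THF, −78 to 0 °C; then 18, PdCl2(DPEphos) (5 mol %), THF, 0 °C to rt
Reagents that add atoms: none
Why: Iodine–lithium exchange and transmetalation give a primary alkylzinc whose stereocentre is β to the metal, and in the Negishi coupling palladium should insert only into the C–Br bond trans to the bulky C6 substituent (trans-selective monoalkylation of a 1,1-dibromoalkene), the ester and the peroxide tolerating the organozinc.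

Step 16
Reactants: 29 methyl 2-[(3R,4R,6R)-6-[(1Z,4R,5E)-2-bromo-4-ethylocta-1,5-dienyl]-4,6-diethyl-1,2-dioxan-3-yl]acetate
Product: 30 methyl 2-[(3R,4R,6R)-4,6-diethyl-6-[(1E,4R,5E)-4-ethyl-2-methylocta-1,5-dienyl]-1,2-dioxan-3-yl]acetate
Conditions: Me2Zn (2 equiv), Pd(PtBu3)2 (5 mol %), THF, rt
Reagents that add atoms: dimethylzinc, C[Zn]C
Why: A second Negishi coupling replaces the remaining alkenyl bromide by methyl with retention, which should give the 7E olefin with methyl cis and C9 trans to C6.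

Step 17
Reactants: 30 methyl 2-[(3R,4R,6R)-4,6-diethyl-6-[(1E,4R,5E)-4-ethyl-2-methylocta-1,5-dienyl]-1,2-dioxan-3-yl]acetate
Product: 31 2-[(3R,4R,6R)-4,6-diethyl-6-[(1E,4R,5E)-4-ethyl-2-methylocta-1,5-dienyl]-1,2-dioxan-3-yl]acetic acid
Conditions: LiOH, THF/MeOH/H2O, 0 °C to rt; then dilute HCl to pH 3–4
Reagents that add atoms: lithium hydroxide, [Li+].[OH-]
Why: Low-temperature saponification of the methyl ester (ester hydrolysis) should leave the dialkyl peroxide and all four stereocentres untouched.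

Compound list

1 | pent-2-yn-1-ol | CCC#CCO | starting material
2 | cyclic sodium alkenylalanate from trans-hydroalumination of 1 (Al on C3, bound to the alkoxide oxygen, two 2-methoxyethoxy ligands) | CCC1=CCO[Al-]1(OCCOC)OCCOC.[Na+] | intermediate
3 | (2Z)-3-iodopent-2-en-1-ol | CC/C(I)=C/CO | intermediate
4 | tert-butyl-[(2Z)-3-iodopent-2-enoxy]dimethylsilane | CC/C(I)=C/CO[Si](C)(C)C(C)(C)C | intermediate
5 | allyl alcohol (prop-2-en-1-ol) | C=CCO | starting material
6 | triethylaluminium | CC[Al](CC)CC | starting material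
7 | diethylaluminium allyloxide [diethyl(prop-2-enoxy)alumane] | C=CCO[Al](CC)CC | intermediate
8 | (4S)-2,4-diethyl-1,2-oxaluminolane (same spatial arrangement at C4 as 2R in 9) | CC[C@H]1CO[Al](CC)C1 | intermediate
9 | (2R,4Z)-6-[tert-butyl(dimethyl)silyl]oxy-2,4-diethylhex-4-en-1-ol | OC[C@H](CC)C/C(CC)=C\CO[Si](C)(C)C(C)(C)C | intermediate
10 | (2R,4Z)-6-[tert-butyl(dimethyl)silyl]oxy-2,4-diethylhex-4-enal | O=C[C@H](CC)C/C(CC)=C\CO[Si](C)(C)C(C)(C)C | intermediate
11 | tert-butyl-[(2Z,5R)-3,5-diethyl-6,6-dimethoxyhex-2-enoxy]dimethylsilane | COC(OC)[C@H](CC)C/C(CC)=C\CO[Si](C)(C)C(C)(C)C | intermediate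
12 | (2Z,5R)-3,5-diethyl-6,6-dimethoxyhex-2-en-1-ol | COC(OC)[C@H](CC)C/C(CC)=C\CO | intermediate
13 | [(2R,3S)-3-ethyl-3-[(2R)-2-ethyl-3,3-dimethoxypropyl]oxiran-2-yl]methanol | COC(OC)[C@H](CC)C[C@]1(CC)O[C@@H]1CO | intermediate
14 | (2R,3R,5R)-3,5-diethyl-3-hydroperoxy-6,6-dimethoxyhexane-1,2-diol | COC(OC)[C@H](CC)C[C@@](CC)(OO)[C@H](O)CO | intermediate
15 | (1R)-1-[(3R,5R,6RS)-3,5-diethyl-6-methoxy-1,2-dioxan-3-yl]ethane-1,2-diol (anomeric mixture at the methoxy carbon) | OC[C@@H](O)[C@@]1(CC)C[C@@H](CC)C(OC)OO1 | intermediate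
16 | (3R,5R,6RS)-3,5-diethyl-6-methoxy-1,2-dioxane-3-carbaldehyde | O=C[C@@]1(CC)C[C@@H](CC)C(OC)OO1 | intermediate
17 | (3RS,4R,6R)-6-(2,2-dibromoethenyl)-4,6-diethyl-3-methoxy-1,2-dioxane | BrC(Br)=C[C@@]1(CC)C[C@@H](CC)C(OC)OO1 | intermediate
18 | methyl 2-[(3R,4R,6R)-6-(2,2-dibromoethenyl)-4,6-diethyl-1,2-dioxan-3-yl]acetate | BrC(Br)=C[C@@]1(CC)C[C@@H](CC)[C@@H](CC(=O)OC)OO1 | intermediate
19 | (3E)-hex-3-enoic acid | CC/C=C/CC(=O)O | starting material
20 | (4S)-4-benzyl-1,3-oxazolidin-2-one | O=C1N[C@@H](Cc2ccccc2)CO1 | starting material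
21 | (3E)-hex-3-enoic pivalic anhydride | CC/C=C/CC(=O)OC(=O)C(C)(C)C | intermediate
22 | (4S)-4-benzyl-3-[(3E)-hex-3-enoyl]-1,3-oxazolidin-2-one | CC/C=C/CC(=O)N1[C@@H](Cc2ccccc2)COC1=O | intermediate
23 | sodium Z-enolate of 22 | CC/C=C/C=C(\[O-])N1[C@@H](Cc2ccccc2)COC1=O.[Na+] | intermediate
24 | (4S)-4-benzyl-3-[(2S,3E)-2-ethylhex-3-enoyl]-1,3-oxazolidin-2-one | CC/C=C/[C@H](CC)C(=O)N1[C@@H](Cc2ccccc2)COC1=O | intermediate
25 | (2S,3E)-2-ethylhex-3-en-1-ol | CC/C=C/[C@H](CC)CO | intermediate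
26 | (3S,4E)-3-(iodomethyl)hept-4-ene | CC/C=C/[C@H](CC)CI | intermediate
27 | [(2S,3E)-2-ethylhex-3-enyl]lithium | CC/C=C/[C@H](CC)C[Li] | intermediate
28 | bromo[(2S,3E)-2-ethylhex-3-enyl]zinc | CC/C=C/[C@H](CC)C[Zn]Br | intermediate
29 | methyl 2-[(3R,4R,6R)-6-[(1Z,4R,5E)-2-bromo-4-ethylocta-1,5-dienyl]-4,6-diethyl-1,2-dioxan-3-yl]acetate | CC/C=C/[C@H](CC)C/C(Br)=C/[C@@]1(CC)C[C@@H](CC)[C@@H](CC(=O)OC)OO1 | intermediate
30 | methyl 2-[(3R,4R,6R)-4,6-diethyl-6-[(1E,4R,5E)-4-ethyl-2-methylocta-1,5-dienyl]-1,2-dioxan-3-yl]acetate | CC/C=C/[C@H](CC)C/C(C)=C/[C@@]1(CC)C[C@@H](CC)[C@@H](CC(=O)OC)OO1 | intermediate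
31 | 2-[(3R,4R,6R)-4,6-diethyl-6-[(1E,4R,5E)-4-ethyl-2-methylocta-1,5-dienyl]-1,2-dioxan-3-yl]acetic acid | CC/C=C/[C@H](CC)C/C(C)=C/[C@@]1(CC)C[C@@H](CC)[C@@H](CC(=O)O)OO1 | target

Total step count: 17 (13 on the main line, 4 for the side-chain iodide).
Longest linear sequence: 13 steps (steps 1–10 and 15–17, from pent-2-yn-1-ol).

Steps most likely to fail

Step 3. The ethylalumination may give incomplete enantiofacial control, and ethyl groups left on aluminium may compete with the branched alkyl in the transfer to palladium, consuming the iodide. The fallback sets out from 4 and returns at 9, and it fixes C4 with an auxiliary in place of the catalyst. Iodine–lithium exchange on 4 (t-BuLi, Et2O, −78 °C) and trapping with paraformaldehyde would give (2Z)-4-[tert-butyl(dimethyl)silyl]oxy-2-ethylbut-2-en-1-ol F1. Mesylation and LiBr displacement would give tert-butyl-[(2Z)-3-(bromomethyl)pent-2-enoxy]dimethylsilane F2. Auxiliary 20 is N-acylated with butanoyl chloride (n-BuLi, THF, −78 °C) to (4S)-4-benzyl-3-butanoyl-1,3-oxazolidin-2-one F3. Its sodium enolate (NaN(SiMe3)2, THF, −78 °C) is alkylated by F2 in an Evans alkylation to (4S)-4-benzyl-3-[(2R,4Z)-6-[tert-butyl(dimethyl)silyl]oxy-2,4-diethylhex-4-enoyl]-1,3-oxazolidin-2-one F4, and LiBH4 reduction returns 9.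

Step 7. The epoxide may ionise to a tertiary cation and lose stereospecificity at C6. The acetal oxygen or the new hydroxyl groups may capture C6 or C3 in place of the peroxide, and excess H2O2 may leave a hydroperoxy group at C3. The fallback sets out from 9 and returns at 16; it keeps C3 as a non-participating ester during perhydrolysis and closes the ring from a protected hydroperoxide.
- Acetylation of 9 (Ac2O, pyridine) would give (2R,4Z)-6-[tert-butyl(dimethyl)silyl]oxy-2,4-diethylhex-4-enyl acetate F5.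
- HF·pyridine would give (2R,4Z)-2,4-diethyl-6-hydroxyhex-4-enyl acetate F6.
- Sharpless epoxidation as in step 6 would give [(2R)-2-[[(2S,3R)-2-ethyl-3-(hydroxymethyl)oxiran-2-yl]methyl]butyl] acetate F7.
- Perhydrolysis (H2O2, cat. H3PMo12O40, Et2O) would give (2R,4R,5R)-2,4-diethyl-4-hydroperoxy-5,6-dihydroxyhexyl acetate F8.
- 2-Methoxypropene with PPTS would protect the hydroperoxide as its peroxyketal and the diol as its acetonide, giving (2R,4R)-4-[(4R)-2,2-dimethyl-1,3-dioxolan-4-yl]-2-ethyl-4-[(2-methoxypropan-2-yl)peroxy]hexyl acetate F9.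
- K2CO3 in MeOH would give the alcohol (2R,4R)-4-[(4R)-2,2-dimethyl-1,3-dioxolan-4-yl]-2-ethyl-4-[(2-methoxypropan-2-yl)peroxy]hexan-1-ol F10.
- Dess–Martin oxidation would give the aldehyde (2R,4R)-4-[(4R)-2,2-dimethyl-1,3-dioxolan-4-yl]-2-ethyl-4-[(2-methoxypropan-2-yl)peroxy]hexanal F11.
- PPTS and HC(OMe)3 in MeOH would free the hydroperoxide, which adds to the aldehyde and is fixed as (3RS,4R,6R)-6-[(4R)-2,2-dimethyl-1,3-dioxolan-4-yl]-4,6-diethyl-3-methoxy-1,2-dioxane F12.
- H5IO6 in Et2O would cleave the acetonide and the glycol to return 16.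

Step 10. The Lewis acid may fragment the peroxide through the peroxycarbenium ion, or the ketene acetal may attack with poor facial selectivity. The fallback sets out from 17 and returns at 18; it uses a Hosomi–Sakurai allylation, for which axial attack on six-membered carbenium ions is best established, followed by oxidative degradation. Allyltrimethylsilane and SnCl4 (CH2Cl2, −78 °C) would give (3R,4R,6R)-6-(2,2-dibromoethenyl)-4,6-diethyl-3-(prop-2-enyl)-1,2-dioxane F13. Lemieux–Johnson cleavage (cat. OsO4, NaIO4, 2,6-lutidine) of the terminal olefin would give 2-[(3R,4R,6R)-6-(2,2-dibromoethenyl)-4,6-diethyl-1,2-dioxan-3-yl]acetaldehyde F14. Pinnick oxidation (NaClO2, NaH2PO4, 2-methylbut-2-ene) would give 2-[(3R,4R,6R)-6-(2,2-dibromoethenyl)-4,6-diethyl-1,2-dioxan-3-yl]acetic acid F15, and trimethylsilyldiazomethane in MeOH returns 18.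

Further compounds

F1 | step 3 | (2Z)-4-[tert-butyl(dimethyl)silyl]oxy-2-ethylbut-2-en-1-ol | OC/C(CC)=C\CO[Si](C)(C)C(C)(C)C
F2 | step 3 | tert-butyl-[(2Z)-3-(bromomethyl)pent-2-enoxy]dimethylsilane | BrC/C(CC)=C\CO[Si](C)(C)C(C)(C)C
F3 | step 3 | (4S)-4-benzyl-3-butanoyl-1,3-oxazolidin-2-one | CCCC(=O)N1[C@@H](Cc2ccccc2)COC1=O
F4 | step 3 | (4S)-4-benzyl-3-[(2R,4Z)-6-[tert-butyl(dimethyl)silyl]oxy-2,4-diethylhex-4-enoyl]-1,3-oxazolidin-2-one | O=C([C@H](CC)C/C(CC)=C\CO[Si](C)(C)C(C)(C)C)N1[C@@H](Cc2ccccc2)COC1=O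
F5 | step 7 | (2R,4Z)-6-[tert-butyl(dimethyl)silyl]oxy-2,4-diethylhex-4-enyl acetate | CC(=O)OC[C@H](CC)C/C(CC)=C\CO[Si](C)(C)C(C)(C)C
F6 | step 7 | (2R,4Z)-2,4-diethyl-6-hydroxyhex-4-enyl acetate | CC(=O)OC[C@H](CC)C/C(CC)=C\CO
F7 | step 7 | [(2R)-2-[[(2S,3R)-2-ethyl-3-(hydroxymethyl)oxiran-2-yl]methyl]butyl] acetate | CC(=O)OC[C@H](CC)C[C@]1(CC)O[C@@H]1CO
F8 | step 7 | (2R,4R,5R)-2,4-diethyl-4-hydroperoxy-5,6-dihydroxyhexyl acetate | CC(=O)OC[C@H](CC)C[C@@](CC)(OO)[C@H](O)CO
F9 | step 7 | (2R,4R)-4-[(4R)-2,2-dimethyl-1,3-dioxolan-4-yl]-2-ethyl-4-[(2-methoxypropan-2-yl)peroxy]hexyl acetate | CC(=O)OC[C@H](CC)C[C@@](CC)(OOC(C)(C)OC)[C@H]1COC(C)(C)O1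
F10 | step 7 | (2R,4R)-4-[(4R)-2,2-dimethyl-1,3-dioxolan-4-yl]-2-ethyl-4-[(2-methoxypropan-2-yl)peroxy]hexan-1-ol | OC[C@H](CC)C[C@@](CC)(OOC(C)(C)OC)[C@H]1COC(C)(C)O1
F11 | step 7 | (2R,4R)-4-[(4R)-2,2-dimethyl-1,3-dioxolan-4-yl]-2-ethyl-4-[(2-methoxypropan-2-yl)peroxy]hexanal | O=C[C@H](CC)C[C@@](CC)(OOC(C)(C)OC)[C@H]1COC(C)(C)O1
F12 | step 7 | (3RS,4R,6R)-6-[(4R)-2,2-dimethyl-1,3-dioxolan-4-yl]-4,6-diethyl-3-methoxy-1,2-dioxane | CC1(C)OC[C@@H](O1)[C@@]2(CC)C[C@@H](CC)C(OC)OO2
F13 | step 10 | (3R,4R,6R)-6-(2,2-dibromoethenyl)-4,6-diethyl-3-(prop-2-enyl)-1,2-dioxane | BrC(Br)=C[C@@]1(CC)C[C@@H](CC)[C@@H](CC=C)OO1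
F14 | step 10 | 2-[(3R,4R,6R)-6-(2,2-dibromoethenyl)-4,6-diethyl-1,2-dioxan-3-yl]acetaldehyde | BrC(Br)=C[C@@]1(CC)C[C@@H](CC)[C@@H](CC=O)OO1
F15 | step 10 | 2-[(3R,4R,6R)-6-(2,2-dibromoethenyl)-4,6-diethyl-1,2-dioxan-3-yl]acetic acid | BrC(Br)=C[C@@]1(CC)C[C@@H](CC)[C@@H](CC(=O)O)OO1
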